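**Remarks before the route**

- Reading of the SMILES: the target is (−)-epigallocatechin 3-O-gallate-(4β→8)-(+)-gallocatechin. The upper unit is 2R,3R,4R (B ring and gallate cis, the C4 aryl trans to both); the lower unit is 2R,3S (2,3-trans).
- Atom labels: upper unit O1, C2, C3, C4, C4a–C8a with rings A (phloroglucinol), C (pyran), B (pyrogallol); lower unit rings D (phloroglucinol), F (pyran), E (pyrogallol). Lower-unit atoms are written "C8 of ring D", "C6 of ring D".
- Assumption: (+)-gallocatechin, 3,5-bis(benzyloxy)phenol, 3,4,5-tris(benzyloxy)benzaldehyde and 3,4,5-tris(benzyloxy)benzoic acid are taken as catalogue compounds.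
- Assumption: the sense of induction of the chiral acid in step 7 cannot be derived from close precedent. The (R) antipode is written; the (S) antipode is used if the facial sense turns out opposite.

## Analysis of the target

The target joins two flavan units: C4 of an upper epigallocatechin gallate (rings A, C, B, galloyl ester on O3) is bonded to C8 of ring D of a lower gallocatechin (rings D, F, E). The upper unit carries three contiguous stereocentres on ring C (2,3-cis, 3,4-trans); the lower unit carries two on ring F (2,3-trans). The flat ring D lies between the two sets, so neither unit can relay stereochemistry to the other. The feature the route is built on is the upper ring C, O1–C2–C3–C4–C4a–C8a. It is a 2,4-diaryl-3-acyloxychroman in which C4 is a diarylmethine between rings A and D with the phenolic O1 ortho to it, the exocyclic carbon of a latent ring-A o-quinone methide; C2–C3, with aryl and acyloxy cis, is a latent Z-enol ester. Sensitive elements are fourteen phenols including three pyrogallols (air, base), the gallate ester, the acid-labile interflavan C4–C8(D) bond and the benzylic C2–O1 bonds. The difficulties are the 2,3-cis/3,4-trans triad (ring closures under thermodynamic control prefer 2,3-trans), the C8 versus C6 regiochemistry on ring D, a 1:1 union without oligomerisation, and protecting groups that must leave under neutral conditions.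

## Retrosynthetic reasoning

**15 ⇒ 14.** All fourteen O–H groups are carried as benzyl ethers, so the last step is one neutral hydrogenolysis and the free polyphenol never meets acid, base or oxidant.

**14 ⇒ 13 + 12.** Ring C is cut at O1–C2 and C3–C4, a retro oxa-[4+2]. These two cuts remove the pyran ring and all three upper stereocentres in one operation, and the gallate ester becomes part of the 2π component. What remains is the achiral Z-enol ester 12 and the o-quinone methide 13, which is released from carbinol 8 by loss of water. The forward reaction has to control regiochemistry (O1 to the aryl-bearing carbon), keep the Z geometry (2,3-cis), place the acyloxy group trans to the C4 aryl, and choose one face of 13 under catalyst control.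

**8 ⇒ 7 + 6.** The interflavan C4–C8(D) bond is cut as a carbonyl addition of aryllithium 7 to salicylaldehyde 6. The site on ring D is fixed by the halogen of 4, and the union is 1:1 and regiospecific by construction instead of relying on an excess of nucleophile.

**4 ⇒ 3 ⇒ 1, and 6 ⇒ 5.** The bromide 4 comes from 3 by electrophilic bromination at the more reactive C8. Compound 3 is the benzylated chiral-pool flavanol 1, which supplies both lower stereocentres unchanged. Aldehyde 6 comes from the symmetric phenol 5 by ortho-formylation.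

**12 ⇒ 10 + 11, and 10 ⇒ 9.** The enol C–O bond is cut: anti-Markovnikov trans-addition of acid 11 across alkyne 10 gives the Z geometry directly. Alkyne 10 is a one-carbon homologation of aldehyde 9.

## Alternatives that were turned down

**Alternative 1:** (the textbook route) Cut only C4–C8(D) between two intact flavan units. The forward key step is a Lewis-acid-promoted Friedel–Crafts alkylation of 3 by the C4 cation from A1, the perbenzylated 4β-(2-hydroxyethoxy)epigallocatechin gallate; the nucleophile enters trans to the participating gallate. It is reliable, but it forms one bond and sets one stereocentre, and all other stereocentres must be bought as two natural flavanols. The cation is also generated in the presence of a product that is as nucleophilic as 3 (free C6 of ring D, free C6/C8 of ring A), so oligomers are suppressed only by a several-fold excess of the gallocatechin unit, and C8/C6 selectivity rests on inherent bias. It is kept as the fallback, not as the strategy.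

**Alternative 2:** Cut C4–C4a. The forward key step is an intramolecular Friedel–Crafts closure of ring C from the acyclic aryl ether carbinol A2 (ring A attached through O1 to C2, gallate on O3, carbinol at C4 bearing ring D); the C4 cation is captured trans to the gallate through anchimeric assistance. The stereochemical logic is sound, but C2 and C3 must be set separately by an asymmetric oxidation and an invertive benzylic etherification, and A2 needs about eight linear steps of redox and protecting-group work before the closure. The closure itself then builds only one bond and one stereocentre.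

**Alternative 3:** Cut C4–C8(D) at the flavylium oxidation level. Addition of 3 to the 3-galloyloxyflavylium salt A3 would give the 4-aryl-4H-chromene A4, followed by hydrogenation of C2=C3. It was turned down on mechanism. Addition to the planar cation sets C4 without any control element. Syn delivery of H2 to the tetrasubstituted enol ester from the face opposite the C4 aryl puts H3 trans to that aryl, which gives the 2,3-cis-3,4-cis isomer, not the required 3,4-trans one. No group on the correct face could direct the metal.

Key step: step 7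

## Route

Step 1
Reactants: 1 (+)-gallocatechin
Product: 3 per-O-benzylated gallocatechin (3,5,7,3',4',5'-hexa-O-benzyl-(+)-gallocatechin), via penta-O-benzylgallocatechin 2 (not isolated)
Conditions: BnBr, K2CO3, DMF, 0 °C to rt, Ar; then NaH, BnBr, Bu4NI (cat.), 0 °C to rt
Reagents that add atoms: benzyl bromide, BrCc1ccccc1
Why: Williamson etherification: K2CO3 benzylates only the five phenols (2), then NaH ionises the secondary 3-OH for the sixth benzylation. No stereocentre is touched, and low temperature with exclusion of air limits C-benzylation, C2 epimerisation and pyrogallol oxidation.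

Step 2
Reactants: 3 hexa-O-benzyl-(+)-gallocatechin
Product: 4 8-bromo-3,5,7,3',4',5'-hexa-O-benzyl-(+)-gallocatechin
Conditions: NBS (1.05 equiv), CH2Cl2, −78 °C to −20 °C, dark
Reagents that add atoms: N-bromosuccinimide, O=C1CCC(=O)N1Br
Why: Electrophilic aromatic bromination of the phloroglucinol-type ring D; C8 (between O1 and the 7-benzyloxy group) is the inherently more reactive site of benzylated flavan-3-ols. One equivalent at low temperature should stop at the 8-monobromide and leave the less activated ring E alone.

Step 3
Reactants: 5 3,5-bis(benzyloxy)phenol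
Product: 6 2,4-bis(benzyloxy)-6-hydroxybenzaldehyde
Conditions: MgCl2, Et3N, (CH2O)n, MeCN, reflux; 1 M HCl work-up
Reagents that add atoms: paraformaldehyde (as formaldehyde), C=O
Why: Magnesium-mediated ortho-formylation (Casnati–Skattebøl): the magnesium phenoxide delivers formaldehyde to the ortho carbon through a chelate and a second formaldehyde oxidises the benzylic alkoxide. The two ortho positions of 5 are equivalent and the para position is not reached.

Step 4
Reactants: 4 8-bromo-hexa-O-benzyl-(+)-gallocatechin; 6 2,4-bis(benzyloxy)-6-hydroxybenzaldehyde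
Product: 8 [2,4-bis(benzyloxy)-6-hydroxyphenyl](hexa-O-benzylgallocatechin-8-yl)methanol as a mixture of carbinol epimers, via aryllithium 7 (not isolated)
Conditions: 4, n-BuLi, THF, −78 °C; then sodium phenoxide of 6 (6, NaH, THF, 0 °C), −78 °C to −20 °C; sat. NH4Cl, 0 °C; used crude
Reagents that add atoms: none
Why: Bromine–lithium exchange at −78 °C is faster than any attack on benzyl ethers and fixes the union at C8 of ring D. Aryllithium 7 adds 1,2 to the aldehyde, whose phenol is masked in situ as the phenoxide so that one equivalent of 7 suffices. The carbinol centre forms without control and is erased in step 7.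

Step 5
Reactants: 9 3,4,5-tris(benzyloxy)benzaldehyde
Product: 10 1,2,3-tris(benzyloxy)-5-ethynylbenzene
Conditions: dimethyl (1-diazo-2-oxopropyl)phosphonate, K2CO3, MeOH/THF, 0 °C to rt
Reagents that add atoms: dimethyl (1-diazo-2-oxopropyl)phosphonate (Ohira–Bestmann reagent), CC(=O)C(=[N+]=[N-])P(=O)(OC)OC
Why: Seyferth–Gilbert homologation: methanolysis frees the diazomethylphosphonate anion, Horner–Wadsworth–Emmons-type olefination and loss of N2 give an alkylidene carbene, and a 1,2-H shift gives the alkyne. The mild carbonate conditions leave the benzyl ethers alone.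

Step 6
Reactants: 10 1,2,3-tris(benzyloxy)-5-ethynylbenzene; 11 3,4,5-tris(benzyloxy)benzoic acid
Product: 12 (Z)-2-[3,4,5-tris(benzyloxy)phenyl]ethenyl 3,4,5-tris(benzyloxy)benzoate
Conditions: [Ru(η3-methallyl)2(dppb)] (cat.), toluene, 65 °C
Reagents that add atoms: none
Why: Ruthenium-catalysed anti-Markovnikov hydro-oxycarbonylation of a terminal alkyne: the carboxylate adds to the α-carbon of a Ru-vinylidene and protonolysis of the alkenyl–Ru bond releases the enol ester with O and aryl cis (Z). The step is atom-economic and uses no acid or base that could touch benzyl ethers.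

Step 7
Reactants: 8 [2,4-bis(benzyloxy)-6-hydroxyphenyl](hexa-O-benzylgallocatechin-8-yl)methanol; 12 (Z)-enol gallate
Product: 14 tetradeca-O-benzyl derivative of the target (5,7,3',4',5'-penta-O-benzylepigallocatechin 3-O-(3,4,5-tri-O-benzylgallate)-(4β→8)-hexa-O-benzylgallocatechin), via o-quinone methide 13 (not isolated)
Conditions: (R)-3,3'-bis(2,4,6-triisopropylphenyl)-BINOL N-triflylphosphoramide (10 mol%), 12 (3 equiv), 5 Å MS, PhCl, −30 °C, slow addition of 8
Reagents that add atoms: none
Why: Proposed new method: the acid dehydrates 8 to the ring-A o-quinone methide 13 (O1=C8a–C4a=C4, held as a hydrogen-bonded ion pair with the chiral phosphoramide anion), which reacts as a 1-oxadiene with the Z-enol ester 12 in an inverse-electron-demand oxa-[4+2] cycloaddition; the closest known reaction type is the chiral Brønsted acid-catalysed [4+2] of o-hydroxybenzhydrol-derived o-quinone methides with styrenes to 2,4-diarylchromans, which has not been run with a β-acyloxystyrene. Ring C closes in a concerted but asynchronous six-membered [4π+2π] mode in which C4–C3 bonding leads and O1–C2 bonding follows within the ion pair. Regiochemistry: the alkene carbon β to the trialkoxyphenyl ring (the future C3) is the nucleophilic terminus, because the charge developing at C2 is a benzylic cation para to a benzyloxy group, whereas the other orientation would need a poorly stabilised acyloxycarbenium ion. C2/C3: suprafacial addition across the Z-alkene keeps the B ring and the O-galloyl group cis. C3/C4: the O-galloyl group and the perpendicular, di-ortho-substituted ring D on C4 avoid each other across the forming C3–C4 bond (E-13 with exo approach and Z-13 with endo approach both lead to the same product), so they end up trans. Absolute sense: ring D and its remote stereocentres cannot bias the diene faces, so the catalyst anion has to block one face and direct 12 to the face of C4 from which ring D, C4a and H appear clockwise along the forming bond (the Si face), which gives 2R,3R,4R. The step therefore needs regio-control (from the aryl group), cis-retention (from concertedness; a long-lived benzylic cation would leak to 2,3-trans), trans-selectivity (steric) and facial selectivity (catalyst), and the cycloaddition must outrun Friedel–Crafts attack by C6 of ring D of a second molecule, hence the excess of 12 and the slow addition of 8.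

Step 8
Reactants: 14 tetradeca-O-benzyl derivative of the target
Product: 15 (−)-epigallocatechin 3-O-gallate-(4β→8)-(+)-gallocatechin (target)
Conditions: H2 (1 atm), Pd(OH)2/C, THF/MeOH/H2O, rt; filtration under Ar, Sephadex LH-20, lyophilisation
Reagents that add atoms: none
Why: Heterogeneous hydrogenolysis of thirteen aryl benzyl ethers and one alkyl benzyl ether under neutral conditions. The gallate ester, the interflavan C4–C8(D) bond and the C2–O1 bonds of both pyran rings are expected to survive, as is usual for benzylated proanthocyanidin gallates, and no stereocentre is touched.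

## Compound list

1 | (+)-gallocatechin, (2R,3S)-2-(3,4,5-trihydroxyphenyl)chromane-3,5,7-triol | c1c(O)cc(O)c2c1O[C@H](c1cc(O)c(O)c(O)c1)[C@@H](O)C2 | starting material
2 | 5,7,3',4',5'-penta-O-benzyl-(+)-gallocatechin (free 3-OH) | c1c(OCc3ccccc3)cc(OCc3ccccc3)c2c1O[C@H](c1cc(OCc3ccccc3)c(OCc3ccccc3)c(OCc3ccccc3)c1)[C@@H](O)C2 | intermediate
3 | 3,5,7,3',4',5'-hexa-O-benzyl-(+)-gallocatechin | c1c(OCc3ccccc3)cc(OCc3ccccc3)c2c1O[C@H](c1cc(OCc3ccccc3)c(OCc3ccccc3)c(OCc3ccccc3)c1)[C@@H](OCc3ccccc3)C2 | intermediate
4 | 8-bromo-3,5,7,3',4',5'-hexa-O-benzyl-(+)-gallocatechin | Brc1c(OCc3ccccc3)cc(OCc3ccccc3)c2c1O[C@H](c1cc(OCc3ccccc3)c(OCc3ccccc3)c(OCc3ccccc3)c1)[C@@H](OCc3ccccc3)C2 | intermediate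
5 | 3,5-bis(benzyloxy)phenol | Oc1cc(OCc2ccccc2)cc(OCc2ccccc2)c1 | starting material
6 | 2,4-bis(benzyloxy)-6-hydroxybenzaldehyde | O=Cc1c(O)cc(OCc2ccccc2)cc1OCc1ccccc1 | intermediate
7 | 8-lithio-3,5,7,3',4',5'-hexa-O-benzyl-(+)-gallocatechin | [Li]c1c(OCc3ccccc3)cc(OCc3ccccc3)c2c1O[C@H](c1cc(OCc3ccccc3)c(OCc3ccccc3)c(OCc3ccccc3)c1)[C@@H](OCc3ccccc3)C2 | intermediate
8 | [2,4-bis(benzyloxy)-6-hydroxyphenyl](hexa-O-benzylgallocatechin-8-yl)methanol, carbinol epimers | OC(c1c(O)cc(OCc3ccccc3)cc1OCc1ccccc1)c1c(OCc3ccccc3)cc(OCc3ccccc3)c2c1O[C@H](c1cc(OCc3ccccc3)c(OCc3ccccc3)c(OCc3ccccc3)c1)[C@@H](OCc3ccccc3)C2 | intermediate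
9 | 3,4,5-tris(benzyloxy)benzaldehyde | O=Cc1cc(OCc2ccccc2)c(OCc2ccccc2)c(OCc2ccccc2)c1 | starting material
10 | 1,2,3-tris(benzyloxy)-5-ethynylbenzene | C#Cc1cc(OCc2ccccc2)c(OCc2ccccc2)c(OCc2ccccc2)c1 | intermediate
11 | 3,4,5-tris(benzyloxy)benzoic acid | OC(=O)c1cc(OCc2ccccc2)c(OCc2ccccc2)c(OCc2ccccc2)c1 | starting material
12 | (Z)-2-[3,4,5-tris(benzyloxy)phenyl]ethenyl 3,4,5-tris(benzyloxy)benzoate | O=C(O/C=C\c1cc(OCc2ccccc2)c(OCc2ccccc2)c(OCc2ccccc2)c1)c1cc(OCc2ccccc2)c(OCc2ccccc2)c(OCc2ccccc2)c1 | intermediate
13 | 3,5-bis(benzyloxy)-6-[(hexa-O-benzylgallocatechin-8-yl)methylidene]cyclohexa-2,4-dien-1-one (ring-A o-quinone methide, E/Z not fixed) | O=C1C=C(OCc3ccccc3)C=C(OCc3ccccc3)C1=Cc1c(OCc3ccccc3)cc(OCc3ccccc3)c2c1O[C@H](c1cc(OCc3ccccc3)c(OCc3ccccc3)c(OCc3ccccc3)c1)[C@@H](OCc3ccccc3)C2 | intermediate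
14 | 5,7,3',4',5'-penta-O-benzyl-(−)-epigallocatechin 3-O-(3,4,5-tri-O-benzylgallate)-(4β→8)-3,5,7,3',4',5'-hexa-O-benzyl-(+)-gallocatechin | O=C(O[C@@H]1[C@@H](c2c(OCc4ccccc4)cc(OCc4ccccc4)c3c2O[C@H](c2cc(OCc4ccccc4)c(OCc4ccccc4)c(OCc4ccccc4)c2)[C@@H](OCc4ccccc4)C3)c2c(OCc4ccccc4)cc(OCc4ccccc4)cc2O[C@@H]1c1cc(OCc4ccccc4)c(OCc4ccccc4)c(OCc4ccccc4)c1)c1cc(OCc4ccccc4)c(OCc4ccccc4)c(OCc4ccccc4)c1 | intermediate
15 | (−)-epigallocatechin 3-O-gallate-(4β→8)-(+)-gallocatechin (CNP0194932.1) | O=C(O[C@@H]1[C@@H](c2c(O)cc(O)c3c2O[C@H](c2cc(O)c(O)c(O)c2)[C@@H](O)C3)c2c(O)cc(O)cc2O[C@@H]1c1cc(O)c(O)c(O)c1)c1cc(O)c(O)c(O)c1 | target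

## Step count and risk

Total step count: 8. Longest linear sequence: 5 steps (1, 2, 4, 7, 8).

**Step 7 (key step, proposed new method).** Most likely to go wrong:
- loss of the 2,3-cis relationship, either through a stepwise path with a free benzylic cation at C2 or through acid-catalysed Z-to-E isomerisation of 12 before it reacts;
- poor facial selectivity, because the ion pair is loose around two di-ortho-substituted aryl groups;
- Friedel–Crafts self-condensation of 13 through C6 of ring D outrunning a slow cycloaddition with a weakly nucleophilic enol ester.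

Fallback with known chemistry, setting out from 3 and 11 and returning at 14: commercial (−)-epigallocatechin F1 is benzylated on its five phenols (BnBr, K2CO3, DMF) to penta-O-benzylepigallocatechin F2. Oxidation at C4 with DDQ in CH2Cl2 in the presence of 2-ethoxyethanol gives the 4β-(2-ethoxyethoxy) ether F3. Steglich esterification with 11 (DCC, DMAP) gives the gallate F4. TMSOTf-catalysed Friedel–Crafts coupling of F4 with an excess of 3 in CH2Cl2 at −78 °C forms C4–C8(D) trans to the participating gallate and gives 14, which enters step 8.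

**Step 4.** Most likely to go wrong: slow addition between two di-ortho-substituted partners, with proton transfer to 7 (reduction back to 3) competing, and premature loss of water from the very electron-rich carbinol on work-up. Fallback with reversed polarity, setting out from 4 and 5 and returning at 8: 4 is lithiated as before and quenched with DMF to give the 8-carbaldehyde F5. Phenol 5 is converted with EtMgBr in toluene into the bromomagnesium phenoxide F6. F6 adds to F5 ortho-specifically through a chelated six-membered transition state (magnesium phenoxide ortho-hydroxyalkylation; both ortho positions of 5 are equivalent) and gives 8 after NH4Cl work-up, without the salicylaldehyde 6.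

**Step 6.** Most likely to go wrong: erosion of Z-selectivity, Markovnikov addition or alkyne dimerisation with an electron-rich aryl alkyne and a hindered, poorly soluble acid. Fallback that builds the enol C–O bond by cross-coupling, setting out from 10 and 11 and returning at 12: Z-selective (formal trans) hydroboration of 10 with pinacolborane under Ru–PNP pincer catalysis gives the (Z)-alkenylboronate F7. KHF2 in MeOH/H2O converts it into the potassium (Z)-alkenyltrifluoroborate F8. Copper-catalysed oxidative C–O coupling of F8 with 11 (Cu(OAc)2, DMAP, 4 Å MS, O2, Chan–Lam type) gives 12 with retention of the alkene geometry.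

## Further compounds

F1 | step 7 | (−)-epigallocatechin (purchased) | O[C@@H]1Cc2c(O)cc(O)cc2O[C@@H]1c1cc(O)c(O)c(O)c1
F2 | step 7 | 5,7,3',4',5'-penta-O-benzyl-(−)-epigallocatechin | O[C@@H]1Cc2c(OCc3ccccc3)cc(OCc3ccccc3)cc2O[C@@H]1c1cc(OCc3ccccc3)c(OCc3ccccc3)c(OCc3ccccc3)c1
F3 | step 7 | 5,7,3',4',5'-penta-O-benzyl-4β-(2-ethoxyethoxy)epigallocatechin | O[C@@H]1[C@@H](OCCOCC)c2c(OCc3ccccc3)cc(OCc3ccccc3)cc2O[C@@H]1c1cc(OCc3ccccc3)c(OCc3ccccc3)c(OCc3ccccc3)c1
F4 | step 7 | 5,7,3',4',5'-penta-O-benzyl-4β-(2-ethoxyethoxy)epigallocatechin 3-O-(3,4,5-tri-O-benzylgallate) | O=C(O[C@@H]1[C@@H](OCCOCC)c2c(OCc3ccccc3)cc(OCc3ccccc3)cc2O[C@@H]1c1cc(OCc3ccccc3)c(OCc3ccccc3)c(OCc3ccccc3)c1)c1cc(OCc3ccccc3)c(OCc3ccccc3)c(OCc3ccccc3)c1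
F5 | step 4 | 3,5,7,3',4',5'-hexa-O-benzyl-(+)-gallocatechin-8-carbaldehyde | O=Cc1c(OCc3ccccc3)cc(OCc3ccccc3)c2c1O[C@H](c1cc(OCc3ccccc3)c(OCc3ccccc3)c(OCc3ccccc3)c1)[C@@H](OCc3ccccc3)C2
F6 | step 4 | bromomagnesium 3,5-bis(benzyloxy)phenoxide | Br[Mg]Oc1cc(OCc2ccccc2)cc(OCc2ccccc2)c1
F7 | step 6 | (Z)-2-{2-[3,4,5-tris(benzyloxy)phenyl]ethenyl}-4,4,5,5-tetramethyl-1,3,2-dioxaborolane | CC1(C)OB(/C=C\c2cc(OCc3ccccc3)c(OCc3ccccc3)c(OCc3ccccc3)c2)OC1(C)C
F8 | step 6 | potassium (Z)-{2-[3,4,5-tris(benzyloxy)phenyl]ethenyl}trifluoroborate | [K+].F[B-](F)(F)/C=C\c1cc(OCc2ccccc2)c(OCc2ccccc2)c(OCc2ccccc2)c1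
A1 | alternative 1 | 5,7,3',4',5'-penta-O-benzyl-4β-(2-hydroxyethoxy)epigallocatechin 3-O-(3,4,5-tri-O-benzylgallate) | O=C(O[C@@H]1[C@@H](OCCO)c2c(OCc3ccccc3)cc(OCc3ccccc3)cc2O[C@@H]1c1cc(OCc3ccccc3)c(OCc3ccccc3)c(OCc3ccccc3)c1)c1cc(OCc3ccccc3)c(OCc3ccccc3)c(OCc3ccccc3)c1
A2 | alternative 2 | acyclic aryl ether carbinol: (2R,3R-configured as in the target) 1-[3,5-bis(benzyloxy)phenoxy]-1-[3,4,5-tris(benzyloxy)phenyl]-3-hydroxy-3-(hexa-O-benzylgallocatechin-8-yl)propan-2-yl 3,4,5-tris(benzyloxy)benzoate, carbinol epimers | O=C(O[C@H](C(O)c1c(OCc4ccccc4)cc(OCc4ccccc4)c2c1O[C@H](c1cc(OCc4ccccc4)c(OCc4ccccc4)c(OCc4ccccc4)c1)[C@@H](OCc4ccccc4)C2)[C@H](Oc1cc(OCc4ccccc4)cc(OCc4ccccc4)c1)c1cc(OCc4ccccc4)c(OCc4ccccc4)c(OCc4ccccc4)c1)c1cc(OCc4ccccc4)c(OCc4ccccc4)c(OCc4ccccc4)c1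
A3 | alternative 3 | 5,7-bis(benzyloxy)-2-[3,4,5-tris(benzyloxy)phenyl]-3-[3,4,5-tris(benzyloxy)benzoyloxy]chromenylium hexafluorophosphate | O=C(Oc1cc2c(OCc3ccccc3)cc(OCc3ccccc3)cc2[o+]c1-c1cc(OCc3ccccc3)c(OCc3ccccc3)c(OCc3ccccc3)c1)c1cc(OCc3ccccc3)c(OCc3ccccc3)c(OCc3ccccc3)c1.F[P-](F)(F)(F)(F)F
A4 | alternative 3 | 5,7-bis(benzyloxy)-4-(hexa-O-benzylgallocatechin-8-yl)-2-[3,4,5-tris(benzyloxy)phenyl]-4H-chromen-3-yl 3,4,5-tris(benzyloxy)benzoate, C4 epimers | O=C(OC1=C(c2cc(OCc4ccccc4)c(OCc4ccccc4)c(OCc4ccccc4)c2)Oc2cc(OCc4ccccc4)cc(OCc4ccccc4)c2C1c1c(OCc4ccccc4)cc(OCc4ccccc4)c2c1O[C@H](c1cc(OCc4ccccc4)c(OCc4ccccc4)c(OCc4ccccc4)c1)[C@@H](OCc4ccccc4)C2)c1cc(OCc4ccccc4)c(OCc4ccccc4)c(OCc4ccccc4)c1
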